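Ring numbering: C1 (acetoxy carbon), C2, C3=C4 (methyl on C3), C5, C6=C7, C8, C9. The nine-membered ring is not cyclised; it is set free from a cis-fused bicyclo[4.3.0]nonane by breaking the bond shared by its two rings. A Grob fragmentation uses the 1,5-relationship across the ring between the olefinic carbons C3 and C7: the C7 alkoxide expels an antiperiplanar C4 mesylate, the C3–C7 bond breaks, and the (E)-C3=C4 olefin and a C7 ketone (trapped as enol triflate, later the enal) appear in one operation. Three stereocentres vanish, so ring-fusion isomers converge. The precursor is assembled from (S)-citronellic acid and 2-allyl-2-methylcyclopentane-1,3-dione by an Evans syn-aldol and an enamine aldol.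

Key step: step 11

Remark on labels: C1′ is the side-chain stereocentre, C7a and C8a are the formyl carbons on C7 and C8. In the bicyclic intermediates the six-membered ring is C3–C2–C1–C9–C8–C7 and the five-membered ring is C3–C4–C5–C6–C7. Compound 5 is taken as commercially available.
Assumption: step 8 is drawn for the aldol diastereomer whose angular OH is axial on the six-membered ring. The diastereomer with both ring-fusion centres inverted should pass through steps 9 to 11 in the same way and give the same triflate 21.

Step 1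
Reactants: 1 (S)-citronellic acid; 2 (S)-4-benzyl-1,3-oxazolidin-2-one
Product: 4 (4S)-4-benzyl-3-[(3S)-3,7-dimethyloct-6-enoyl]-1,3-oxazolidin-2-one, via mixed pivalic anhydride 3 (not isolated)
Conditions: PivCl, Et3N, THF, −20 °C; then LiCl, 2, −20 °C → rt
Reagents that add atoms: none
Why: Mixed-anhydride N-acylation of the oxazolidinone (LiCl-promoted) should give the Evans imide without touching the C1′ stereocentre, which lies β to the carbonyl.

Step 2
Reactants: 5 2-allyl-2-methylcyclopentane-1,3-dione
Product: 7 2-(1-methyl-2,5-dioxocyclopentyl)acetaldehyde, via secondary ozonide 6 (not isolated)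
Conditions: O3, CH2Cl2, −78 °C; then PPh3, −78 °C → rt
Reagents that add atoms: ozone, [O-][O+]=O
Why: Ozonolysis (Criegee mechanism) with reductive work-up cleaves only the terminal olefin and gives the C1 aldehyde; no stereocentre is involved.

Step 3
Reactants: 4 the imide; 7 the keto aldehyde
Product: 10 (4S)-4-benzyl-3-[(2S,3R)-3-hydroxy-2-[(2S)-6-methylhept-5-en-2-yl]-4-(1-methyl-2,5-dioxocyclopentyl)butanoyl]-1,3-oxazolidin-2-one, via (Z)-dibutylboron enolate 8 (not isolated), via dibutylboron aldolate 9 (not isolated)
Conditions: Bu2BOTf, i-Pr2NEt, CH2Cl2, −78 → 0 °C; 7, −78 → 0 °C; then pH 7 buffer, MeOH, H2O2, 0 °C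
Reagents that add atoms: none
Why: Evans syn-aldol: the (Z)-boron enolate adds to the aldehyde (far more electrophilic than the hindered ring ketones) through a Zimmerman–Traxler chair on the face opposite the benzyl group of the (S)-auxiliary, which sets C9 and C1 together (2S,3R in the adduct, the trans C1–O/C9 side-chain relationship of the target) independently of the remote C1′ centre.

Step 4
Reactants: 10 the aldol adduct
Product: 11 tert-butyldimethylsilyl ether of 10 at the C1 oxygen
Conditions: TBSOTf, 2,6-lutidine, CH2Cl2, −78 → 0 °C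
Reagents that add atoms: tert-butyldimethylsilyl trifluoromethanesulfonate, CC(C)(C)[Si](C)(C)OS(=O)(=O)C(F)(F)F
Why: Silylation of the secondary alcohol with the silyl triflate protects the C1 oxygen against retro-aldol, β-elimination and lactol formation in steps 5 to 8.

Step 5
Reactants: 11 the silylated imide
Product: 12 S-ethyl (2S,3R)-3-(tert-butyldimethylsilyloxy)-2-[(2S)-6-methylhept-5-en-2-yl]-4-(1-methyl-2,5-dioxocyclopentyl)butanethioate
Conditions: EtSH, n-BuLi, THF, 0 °C
Reagents that add atoms: ethanethiol (as LiSEt), CCS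
Why: The thiolate attacks the exocyclic imide carbonyl (nucleophilic acyl substitution) and releases the auxiliary; the thioester can later be reduced without a hydride reagent, so the ring ketones survive, and the weakly basic thiolate should not epimerise C9.

Step 6
Reactants: 12 the thioester
Product: 13 (2S,3R)-3-(tert-butyldimethylsilyloxy)-2-[(2S)-6-methylhept-5-en-2-yl]-4-(1-methyl-2,5-dioxocyclopentyl)butanal
Conditions: Et3SiH, Pd/C (10 wt% palladium on carbon), acetone, rt
Reagents that add atoms: none
Why: Fukuyama reduction (palladium-catalysed hydrosilane reduction of a thioester) stops at the aldehyde under neutral conditions and leaves ketones, silyl ether and the trisubstituted olefin alone, so C9 is kept.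

Step 7
Reactants: 13 the C8 aldehyde
Product: 15 (3S,4R)-4-(tert-butyldimethylsilyloxy)-3-[(2S)-6-methylhept-5-en-2-yl]-5-(1-methyl-2,5-dioxocyclopentyl)pentanal, via methyl enol ether 14 (not isolated)
Conditions: Ph3P(CH2OMe)Cl, KN(SiMe3)2, THF, 0 °C; 13, −78 → 0 °C; then 1 M HCl, THF, rt
Reagents that add atoms: (methoxymethyl)triphenylphosphonium chloride, COC[P+](c1ccccc1)(c1ccccc1)c1ccccc1.[Cl-]; water, O
Why: Wittig methoxymethylenation of the aldehyde (much more reactive than the α-quaternary ketones) and hydrolysis of the enol ether amount to a one-carbon homologation that places the formyl carbon C8a and makes C8 the enolisable position, C9 no longer being α to a carbonyl.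

Step 8
Reactants: 15 the homologated aldehyde
Product: 17 cis-fused ketol dimethyl acetal (4-(dimethoxymethyl)-3a-hydroxy-7a-methyl-5-[(2S)-6-methylhept-5-en-2-yl]-6-(tert-butyldimethylsilyloxy)octahydro-1H-inden-1-one; relative configuration as in the compound list), via ketol aldehyde 16 (not isolated)
Conditions: (S)-proline (30 mol%), DMSO, rt; then MeOH, HC(OMe)3, PPTS, rt
Reagents that add atoms: trimethyl orthoformate, COC(OC)OC; methanol, CO
Why: Intramolecular enamine aldol (Hajos–Parrish-type 6-enolexo cyclisation) of the aldehyde onto one of the two diastereotopic ring ketones desymmetrises the dione and closes the six-membered ring, cis-fused of necessity (angular CH3 and OH cis) because of the short tether; a chair transition state with C1–OSi and the C9 side chain equatorial, together with equilibration of the enolisable C8, should place the formyl group equatorial (trans to C9), and acetalisation in the same flask shuts off retro-aldol.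

Step 9
Reactants: 17 the ketol acetal
Product: 18 cis-1,3-diol (C4–OH on the face of the angular CH3 and the C7–OH)
Conditions: Et2BOMe, THF/MeOH (4:1), rt → −78 °C; NaBH4, −78 °C; AcOH quench, MeOH co-evaporation
Reagents that add atoms: none
Why: Narasaka–Prasad-type syn-selective reduction: the diethylboron chelate linking the C7 oxygen and the C4 carbonyl is attacked by external hydride from the face opposite to the chelate and the angular methyl group, so the new C4–OH should come out cis to the C7–OH and to CH3.

Step 10
Reactants: 18 the diol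
Product: 19 C4 methanesulfonate of 18 (tertiary C7–OH free)
Conditions: MsCl, Et3N, CH2Cl2, −20 → 0 °C
Reagents that add atoms: methanesulfonyl chloride, CS(=O)(=O)Cl
Why: Sulfonylation takes place only at the secondary C4–OH, the tertiary C7–OH being unreactive, and fixes the nucleofuge cis to the angular methyl group with retention.

Step 11
Reactants: 19 the hydroxy mesylate
Product: 21 enol triflate of the (E)-cyclononenone (C6=C7–OTf; C1–OTBS; C8–CH(OMe)2), via cyclononenone 20 (not isolated)
Conditions: KN(SiMe3)2 (2.3 equiv), THF, −78 → −10 °C; then PhNTf2, −78 → 0 °C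
Reagents that add atoms: N-phenylbis(trifluoromethanesulfonimide), O=S(=O)(N(c1ccccc1)S(=O)(=O)C(F)(F)F)C(F)(F)F
Why: The potassium alkoxide at C7 pushes electrons into the C3–C7 bond, which breaks as the C3=C4 π bond forms and the mesylate leaves from C4 (concerted, antiperiplanar Grob fragmentation); the excess amide base then deprotonates the new C7 ketone at the less hindered C6H2 and the enolate is O-sulfonylated by PhNTf2. The closest known reaction type is the Grob fragmentation of hydrindane 1,3-diol monosulfonates to (E)-cyclononenones, combined with kinetic enol triflate formation. The nine-membered ring C1–C9 is formed by ring expansion, that is by cleavage of the bond shared by the fused six- and five-membered rings, not by a cyclisation. No sp3 centre is created: the (E) geometry of C3=C4 follows stereospecifically from the mesylate being cis to the angular methyl group (C5 ends cis to CH3 and trans to C2), the C6=C7 enol triflate is cis within the ring because a second trans olefin would be too strained, and C1, C8, C9 and C1′ are untouched. The step needs fragmentation to beat E2 loss of the mesylate and oxetane formation, which the cis-1,3 arrangement of alkoxide and mesylate secures (no backside access), and it needs enolisation at C6 instead of C8, which the bulky base and the branched C8 secure. Because C3, C4 and C7 lose their stereochemistry, both ring-fusion diastereomers from step 8 should converge on 21.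

Step 12
Reactants: 21 the silyl-protected enol triflate
Product: 23 C1 acetate of the enol triflate, via free alcohol 22 (not isolated)
Conditions: Bu4NF, AcOH (1:1), THF, 0 °C → rt; then Ac2O, pyridine, DMAP (cat.), 0 °C → rt
Reagents that add atoms: acetic anhydride, CC(=O)OC(C)=O
Why: Buffered fluoride removes the silyl ether without acid (no acetal exchange with the neighbouring dimethyl acetal) and the liberated secondary alcohol is acetylated in the same flask (DMAP-catalysed acylation) with retention at C1, before the base-sensitive enal exists.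

Step 13
Reactants: 23 the acetoxy enol triflate
Product: 24 (1R,3E,6E,8R,9R)-8-(dimethoxymethyl)-7-formyl-3-methyl-9-[(2S)-6-methylhept-5-en-2-yl]cyclonona-3,6-dien-1-yl acetate
Conditions: Pd(PPh3)4 (5 mol%), CO (1 atm), Bu3SnH (slow addition), THF, 50 °C
Reagents that add atoms: carbon monoxide, [C-]#[O+]
Why: Palladium-catalysed reductive carbonylation (formylation) of the enol triflate (oxidative addition, CO insertion, hydride transfer from the tin hydride) installs C7a as the conjugated aldehyde with the ring-cis geometry of C6=C7 unchanged; the acetate is homoallylic and cannot ionise.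

Step 14
Reactants: 24 the enal acetal
Product: 25 (1R,3E,6E,8R,9R)-7,8-diformyl-3-methyl-9-[(2S)-6-methylhept-5-en-2-yl]cyclonona-3,6-dien-1-yl acetate (target)
Conditions: oxalic acid (0.5 M aq.), THF, 0 °C → rt
Reagents that add atoms: water, O
Why: Mild aqueous acid hydrolyses the dimethyl acetal to the C8 formyl group while acetate and enal survive; C8 should keep its configuration, which is also the favoured trans arrangement to the C9 side chain.

Compound list
1 | (S)-citronellic acid, (3S)-3,7-dimethyloct-6-enoic acid | OC(=O)C[C@@H](C)CCC=C(C)C | starting material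
2 | (S)-4-benzyl-1,3-oxazolidin-2-one | O=C1N[C@@H](Cc2ccccc2)CO1 | starting material
3 | mixed anhydride of 1 with pivalic acid (not isolated) | CC(C)(C)C(=O)OC(=O)C[C@@H](C)CCC=C(C)C | intermediate
4 | (4S)-4-benzyl-3-[(3S)-3,7-dimethyloct-6-enoyl]-1,3-oxazolidin-2-one | O=C1OC[C@H](Cc2ccccc2)N1C(=O)C[C@@H](C)CCC=C(C)C | intermediate
5 | 2-allyl-2-methylcyclopentane-1,3-dione | C=CCC1(C)C(=O)CCC1=O | starting material
6 | secondary ozonide of 5, 2-methyl-2-(1,2,4-trioxolan-3-ylmethyl)cyclopentane-1,3-dione (not isolated) | CC1(CC2OCOO2)C(=O)CCC1=O | intermediate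
7 | 2-(1-methyl-2,5-dioxocyclopentyl)acetaldehyde | O=CCC1(C)C(=O)CCC1=O | intermediate
8 | (Z)-dibutylboron enolate of 4 (not isolated) | CCCCB(CCCC)O/C(N1[C@@H](Cc2ccccc2)COC1=O)=C\[C@@H](C)CCC=C(C)C | intermediate
9 | dibutylboron aldolate of 10 (not isolated) | CCCCB(CCCC)O[C@@H]([C@@H](C(=O)N1[C@@H](Cc2ccccc2)COC1=O)[C@@H](C)CCC=C(C)C)CC1(C)C(=O)CCC1=O | intermediate
10 | (4S)-4-benzyl-3-[(2S,3R)-3-hydroxy-2-[(2S)-6-methylhept-5-en-2-yl]-4-(1-methyl-2,5-dioxocyclopentyl)butanoyl]-1,3-oxazolidin-2-one | O[C@@H]([C@@H](C(=O)N1[C@@H](Cc2ccccc2)COC1=O)[C@@H](C)CCC=C(C)C)CC1(C)C(=O)CCC1=O | intermediate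
11 | tert-butyldimethylsilyl ether of 10 | CC(C)(C)[Si](C)(C)O[C@@H]([C@@H](C(=O)N1[C@@H](Cc2ccccc2)COC1=O)[C@@H](C)CCC=C(C)C)CC1(C)C(=O)CCC1=O | intermediate
12 | S-ethyl (2S,3R)-3-(tert-butyldimethylsilyloxy)-2-[(2S)-6-methylhept-5-en-2-yl]-4-(1-methyl-2,5-dioxocyclopentyl)butanethioate | CC(C)(C)[Si](C)(C)O[C@@H]([C@@H](C(=O)SCC)[C@@H](C)CCC=C(C)C)CC1(C)C(=O)CCC1=O | intermediate
13 | (2S,3R)-3-(tert-butyldimethylsilyloxy)-2-[(2S)-6-methylhept-5-en-2-yl]-4-(1-methyl-2,5-dioxocyclopentyl)butanal | CC(C)(C)[Si](C)(C)O[C@@H]([C@@H](C=O)[C@@H](C)CCC=C(C)C)CC1(C)C(=O)CCC1=O | intermediate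
14 | methyl enol ether from 13 (C8=C8a–OMe, E/Z mixture; not isolated) | CC(C)(C)[Si](C)(C)O[C@@H]([C@@H](C=COC)[C@@H](C)CCC=C(C)C)CC1(C)C(=O)CCC1=O | intermediate
15 | (3S,4R)-4-(tert-butyldimethylsilyloxy)-3-[(2S)-6-methylhept-5-en-2-yl]-5-(1-methyl-2,5-dioxocyclopentyl)pentanal | CC(C)(C)[Si](C)(C)O[C@@H]([C@@H](CC=O)[C@@H](C)CCC=C(C)C)CC1(C)C(=O)CCC1=O | intermediate
16 | cis-fused ketol aldehyde, 6-(tert-butyldimethylsilyloxy)-3a-hydroxy-7a-methyl-5-[(2S)-6-methylhept-5-en-2-yl]-1-oxo-octahydro-1H-indene-4-carbaldehyde; angular CH3, C7–OH, C1–OSi and C8–CHO on one face, C9 side chain on the other (not isolated) | O=C[C@@H]1[C@@H]([C@@H](C)CCC=C(C)C)[C@H](O[Si](C)(C)C(C)(C)C)C[C@@]2(C)C(=O)CC[C@@]12O | intermediate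
17 | dimethyl acetal of 16 | COC(OC)[C@@H]1[C@@H]([C@@H](C)CCC=C(C)C)[C@H](O[Si](C)(C)C(C)(C)C)C[C@@]2(C)C(=O)CC[C@@]12O | intermediate
18 | cis-1,3-diol from 17 (C4–OH cis to angular CH3 and C7–OH) | COC(OC)[C@@H]1[C@@H]([C@@H](C)CCC=C(C)C)[C@H](O[Si](C)(C)C(C)(C)C)C[C@@]2(C)[C@H](O)CC[C@@]12O | intermediate
19 | C4 methanesulfonate of 18 | COC(OC)[C@@H]1[C@@H]([C@@H](C)CCC=C(C)C)[C@H](O[Si](C)(C)C(C)(C)C)C[C@@]2(C)[C@H](OS(C)(=O)=O)CC[C@@]12O | intermediate
20 | (E)-cyclononenone: C7 ketone, (E)-C3=C4, C1–OTBS, C8–CH(OMe)2, C9 side chain; C1, C8, C9, C1′ arranged as in the target (not isolated) | CC(C)(C)[Si](C)(C)O[C@@H]1C/C(C)=C/CCC(=O)[C@H](C(OC)OC)[C@H]1[C@@H](C)CCC=C(C)C | intermediate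
21 | enol triflate of 20 (C6=C7–OTf, ring-cis) | CC(C)(C)[Si](C)(C)O[C@@H]1C/C(C)=C/C/C=C(/OS(=O)(=O)C(F)(F)F)[C@H](C(OC)OC)[C@H]1[C@@H](C)CCC=C(C)C | intermediate
22 | C1 alcohol from 21 (not isolated) | O[C@@H]1C/C(C)=C/C/C=C(/OS(=O)(=O)C(F)(F)F)[C@H](C(OC)OC)[C@H]1[C@@H](C)CCC=C(C)C | intermediate
23 | C1 acetate of 22 | CC(=O)O[C@@H]1C/C(C)=C/C/C=C(/OS(=O)(=O)C(F)(F)F)[C@H](C(OC)OC)[C@H]1[C@@H](C)CCC=C(C)C | intermediate
24 | (1R,3E,6E,8R,9R)-8-(dimethoxymethyl)-7-formyl-3-methyl-9-[(2S)-6-methylhept-5-en-2-yl]cyclonona-3,6-dien-1-yl acetate | CC(=O)O[C@@H]1C/C(C)=C/C/C=C(/C=O)[C@H](C(OC)OC)[C@H]1[C@@H](C)CCC=C(C)C | intermediate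
25 | (1R,3E,6E,8R,9R)-7,8-diformyl-3-methyl-9-[(2S)-6-methylhept-5-en-2-yl]cyclonona-3,6-dien-1-yl acetate | CC(=O)O[C@@H]1C/C(C)=C/C/C=C(/C=O)[C@H](C=O)[C@H]1[C@@H](C)CCC=C(C)C | target

Total step count: 14. Longest linear sequence: 13 steps (steps 1 and 3 to 14; step 2 is the side branch).

Steps most likely to fail

Step 11. The fragmentation may be slower than E2 loss of the mesylate, or the enolate may equilibrate before it is trapped, so that the triflate forms on the C8 side or methoxide is lost from C8a. The fallback separates the two events and makes the enal through a hydrazone. It sets out from mesylate 19: fragmentation alone with KOtBu (1.2 equiv) in THF at 0 °C and isolation of cyclononenone 20. Condensation with 2,4,6-triisopropylbenzenesulfonyl hydrazide should give the arenesulfonylhydrazone F1. A Shapiro reaction (n-BuLi, THF/TMEDA, −78 → 0 °C, then DMF), in which deprotonation occurs on the less substituted C6 side, should give the silyl-protected enal F2. Buffered desilylation (Bu4NF/AcOH) and acetylation (Ac2O, pyridine, DMAP) bring the route back at acetate 24.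

Step 9. Hydride may be delivered to the face that carries the angular methyl group (poor facial selectivity), which would place the C4 oxygen trans to CH3 and lead to the (Z)-olefin on fragmentation. The fallback replaces chelation control by steric shielding. It sets out from ketone 17: silylation of the tertiary C7–OH with 1-(trimethylsilyl)imidazole should give the trimethylsilyl ether F3, in which the face of CH3 and OSiMe3 is blocked. Reduction with LiBH(s-Bu)3 (THF, −78 °C) from the open face should give the alcohol F4, and MsCl/Et3N the mesylate F5. Selective methanolysis of the tertiary silyl ether (PPTS, MeOH, 0 °C) comes back at hydroxy mesylate 19.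

Step 8. The enamine may add reversibly to the hindered ring ketone, so that the aldol stalls, reverts before acetalisation or dehydrates. The fallback uses Lewis-acid activation of the ketone in place of enamine activation of the aldehyde. It sets out from aldehyde 13: the Wittig step is repeated without the acid treatment and enol ether 14 is isolated. BF3·OEt2 in CH2Cl2 at −78 °C should then bring about a Prins-type (Mukaiyama aldol-type) addition of the enol ether carbon C8 to the ring ketone, and quenching with MeOH/HC(OMe)3 captures the oxocarbenium ion as the dimethyl acetal, which comes back at 17.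

Further compounds
F1 | step 11 | 2,4,6-triisopropylbenzenesulfonylhydrazone of cyclononenone 20 | CC(C)(C)[Si](C)(C)O[C@@H]1C/C(C)=C/CCC(=NNS(=O)(=O)c2c(C(C)C)cc(C(C)C)cc2C(C)C)[C@H](C(OC)OC)[C@H]1[C@@H](C)CCC=C(C)C
F2 | step 11 | silyl-protected enal (C7–CHO, C1–OTBS, C8–CH(OMe)2) | CC(C)(C)[Si](C)(C)O[C@@H]1C/C(C)=C/C/C=C(/C=O)[C@H](C(OC)OC)[C@H]1[C@@H](C)CCC=C(C)C
F3 | step 9 | C7–O-trimethylsilyl ether of ketone 17 | COC(OC)[C@@H]1[C@@H]([C@@H](C)CCC=C(C)C)[C@H](O[Si](C)(C)C(C)(C)C)C[C@@]2(C)C(=O)CC[C@@]12O[Si](C)(C)C
F4 | step 9 | C4 alcohol from F3 (OH cis to angular CH3) | COC(OC)[C@@H]1[C@@H]([C@@H](C)CCC=C(C)C)[C@H](O[Si](C)(C)C(C)(C)C)C[C@@]2(C)[C@H](O)CC[C@@]12O[Si](C)(C)C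
F5 | step 9 | C4 methanesulfonate of F4 | COC(OC)[C@@H]1[C@@H]([C@@H](C)CCC=C(C)C)[C@H](O[Si](C)(C)C(C)(C)C)C[C@@]2(C)[C@H](OS(C)(=O)=O)CC[C@@]12O[Si](C)(C)C
F0 | step 8 | none | none
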